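Two questions stand on this flask, which has the charges of the theta run: when it holds most target, and how much.

| flask | starting material | second substrate | free enzyme | remark | time |
|---|---|---|---|---|---|
| theta | 24 mM | 48 mM | 2.4 µM | the very flask that is asked about, followed so far |  |
| flask | 24 mM | 48.0 mM | 2.4 µM |  | 8.0 d |

- theta (time / d: target / %, starting material / %): 0.0833: 32.4, 66.1; 0.167: 55.8, 39.2; 0.333: 78.4, 5.7; 0.833: 62.0, 0; 1.67: 49.7, 0; 3.00: 38.9, 0

(standard deviation of a reading: 0.3 percentage points)

- steps under discussion: second substrate + target -> over-reaction product; starting material + free enzyme <-> first complex; target + free enzyme <-> isomer of the product + free enzyme; first complex -> loaded enzyme + first product; second complex -> free enzyme + target; second substrate + loaded enzyme <-> second complex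

- when, up to 8.0 d, the flask holds most target
- the amount of target, in percent of the starting material charged, at that time

At 0.333 d the theta run reads 78.4% target and 5.7% starting material, so 15.9% of the charge is neither; we call this the lost share. Between 0.167 d and 0.333 d starting material falls by 34 percentage points and the lost share grows by 11 points, so over that interval target is on average made faster than it is lost. At that pace the remaining starting material lasts 0.0282 d, so as a rough estimate of our own we put the top near 0.361 d, and the later readings fall from 62.0% to 38.9%.

The forecast says 0.34 d (0.31 d to 0.38 d) and 78.5% (77.8% to 79.6%), on the ground that the “peak comes when formation equals loss”; its time is earlier than our 0.361 d.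

    second substrate + target → over-reaction product (k = 2.20 × 10⁻⁴ /M/s)
    starting material + free enzyme ⇌ first complex (K = 28.0 /M, k = 1300 /M/s)
    target + free enzyme ⇌ isomer of the product + free enzyme, rate k3*[free enzyme]*[target] forward; the back reaction follows from the equilibrium constant (K = 0.240, k = 5.90 /M/s)
    first complex → loaded enzyme + first product (k = 4.80 /s)
    second complex → free enzyme + target (k = 1.80 /s)
    second substrate + loaded enzyme ⇌ second complex (K = 14.0 /M, k = 440 /M/s)

The flask holds 78.5% at 0.348 d, inside both ranges of the forecast. Its lost share at 0.348 d is 17.5%, up from the 15.9% read at 0.333 d, and it consists of 10.1% over-reaction product and 7.36% isomer of the product. The over-reaction step has no enzyme in it, and the isomer step has. For the neighbour with 0.0060 mM free enzyme, 2.50 times this charge, we keep the starting material and isomer shares and divide the over-reaction share by that factor. This rough estimate gives target 84.5%, and that neighbour at its best holds 84.0%.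

The numbers in the tables are calculated with constants of no real substance; scatter was added.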